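**Plan** (target numbering: C1 prenyl bridgehead, C5 lavandulyl bridgehead, C9 bridging ketone, C2–C3–C4 aroyl-diketone bridge, C6H2–C7H(prenyl)–C8Me2 saturated bridge)
- Cuts, in order: the C3–aroyl bond and the enol methyl ether; C7–H (from C7–SO2Ph); C5–C6 together with C7–prenyl (ring A); C1–C8 (a [3,3] shift from an aryl allyl ether); the aryl–prenyl and aryl–lavandulyl bonds of a 5-methoxyresorcinol core.
- Forward: the arene is built by two directed metalations and dearomatised by Claisen rearrangement to the monocyclic dienone 17 (the later C1–C2–C3–C4–C5–C9 ring). Ring A is then closed by Michael addition and C7 is prenylated in the same flask; the sulfone is removed, the aroyl group added and the protecting groups cleaved.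
- Enabling feature: in 17, C5 lies between the C4 and C9 carbonyl groups (a soft enolate carbon), while the CMe2 arm on quaternary C1 ends in a vinyl sulfone whose CH2 terminus is C6 and whose sulfonyl carbon is C7. One 6-endo addition therefore closes ring A and leaves C7 activated for prenylation.
- Stereochemistry: the side-chain centre comes from (R)-lavandulol. C1 is formed in the Claisen step without facial control (see remark). C5 is dictated by the tether from C1. C7 is set by exo-face protonation in the desulfonylation.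

Key step: step 10

Remark: the lavandulyl stereocentre is too remote to bias the [3,3] shift of step 9, so both C1 epimers are expected; being diastereomers, they are assumed to be separable by chromatography, and only 17 is carried on.
In names, prenyl = 3-methylbut-2-en-1-yl and (S)-lavandulyl = (2S)-5-methyl-2-(prop-1-en-2-yl)hex-4-en-1-yl (the group of (R)-lavandulol; only the descriptor changes). Bicyclic compounds carry the target numbering; exo means the side away from the C2–C3–C4 bridge.

**Step 1**
Reactants: 1 (R)-lavandulol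
Product: 2 (R)-lavandulyl iodide
Conditions: I2, PPh3, imidazole, CH2Cl2, 0 °C → rt
Reagents that add atoms: iodine, II
Why: Garegg–Samuelsson (Appel-type) iodination of a primary alcohol; the stereocentre is β to the reacting carbon and is not touched.

**Step 2**
Reactants: 3 3-methylbuta-1,2-diene
Product: 4 1-iodo-3-methyl-2-(phenylsulfonyl)but-2-ene
Conditions: PhSO2Na, I2, CH2Cl2/H2O, rt, visible light
Reagents that add atoms: sodium benzenesulfinate, [Na+].[O-]S(=O)c1ccccc1; iodine, II
Why: Radical iodosulfonylation of an allene, in which the sulfonyl radical from benzenesulfonyl iodide adds to the central carbon and iodine is delivered to the unsubstituted terminus of the resulting allyl radical, giving the tetrasubstituted vinyl sulfone.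

**Step 3**
Reactants: 5 5-methoxyresorcinol
Product: 6 1-methoxy-3,5-bis(methoxymethoxy)benzene
Conditions: MOMCl, i-Pr2NEt, CH2Cl2, 0 °C → rt
Reagents that add atoms: chloromethyl methyl ether, COCCl
Why: Standard O-alkylation of both phenols, which installs two ortho-directing groups for the metalations that follow.

**Step 4**
Reactants: 6 1-methoxy-3,5-bis(methoxymethoxy)benzene; 2 (R)-lavandulyl iodide
Product: 8 2-[(S)-lavandulyl]-5-methoxy-1,3-bis(methoxymethoxy)benzene, via aryllithium 7 (not isolated)
Conditions: n-BuLi, THF, 0 °C; then 2, CuI (10 mol %), −20 °C → rt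
Reagents that add atoms: none
Why: Directed ortho-metalation at the position flanked by both MOM ethers, followed by copper-catalysed alkylation of the aryl anion with the primary iodide; the side-chain stereocentre is not involved.

**Step 5**
Reactants: 8 2-[(S)-lavandulyl]-5-methoxy-1,3-bis(methoxymethoxy)benzene; 9 prenyl bromide
Product: 11 1-methoxy-3,5-bis(methoxymethoxy)-2-prenyl-4-[(S)-lavandulyl]benzene, via aryllithium 10 (not isolated)
Conditions: n-BuLi, THF, 0 °C; then CuI (10 mol %), prenyl bromide, −78 → 0 °C
Reagents that add atoms: none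
Why: Second directed ortho-metalation at one of the two equivalent positions between OMe and OMOM, then copper-mediated SN2 prenylation; the symmetry of 8 makes the site unambiguous.

**Step 6**
Reactants: 11 1-methoxy-3,5-bis(methoxymethoxy)-2-prenyl-4-[(S)-lavandulyl]benzene
Product: 12 5-methoxy-4-prenyl-2-[(S)-lavandulyl]benzene-1,3-diol
Conditions: HCl (cat.), MeOH, rt
Reagents that add atoms: none
Why: Acid-catalysed acetal exchange cleaves both aryl MOM ethers at room temperature, mild enough to leave the prenyl and isopropenyl double bonds uncyclised.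

**Step 7**
Reactants: 12 5-methoxy-4-prenyl-2-[(S)-lavandulyl]benzene-1,3-diol
Product: 13 3-methoxy-2-prenyl-6-[(S)-lavandulyl]-5-[(triisopropylsilyl)oxy]phenol
Conditions: TIPSCl (1.05 equiv), imidazole, DMF, 0 °C
Reagents that add atoms: triisopropylsilyl chloride, CC(C)[Si](Cl)(C(C)C)C(C)C
Why: Sterically controlled silylation, in which the bulky chloride takes the hydroxyl with one ortho substituent (O4) and leaves the doubly flanked O9–H free.

**Step 8**
Reactants: 13 3-methoxy-2-prenyl-6-[(S)-lavandulyl]-5-[(triisopropylsilyl)oxy]phenol; 4 1-iodo-3-methyl-2-(phenylsulfonyl)but-2-ene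
Product: 14 aryl 3-methyl-2-(phenylsulfonyl)but-2-enyl ether of 13
Conditions: K2CO3, acetone, rt
Reagents that add atoms: none
Why: Williamson etherification of the remaining hindered phenol with a reactive primary allylic iodide (SN2 at CH2).

**Step 9**
Reactants: 14 aryl 3-methyl-2-(phenylsulfonyl)but-2-enyl ether of 13
Product: 17 (4R)-3-hydroxy-5-methoxy-4-[2-methyl-3-(phenylsulfonyl)but-3-en-2-yl]-4-prenyl-2-[(S)-lavandulyl]cyclohexa-2,5-dien-1-one, via cesium phenoxide 15 (not isolated), via cesium enolate 16 (not isolated)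
Conditions: CsF, DMF, 0 → 60 °C; then AcOH, 0 °C; chromatography
Reagents that add atoms: none
Why: Fluoride desilylation unveils the O4 phenoxide, and an aromatic Claisen rearrangement of the allyl ether onto the prenyl-bearing ortho carbon (para to the phenoxide) gives the cross-conjugated β-diketonate of 17 directly; in the absence of a proton source this enolate cannot go on to a Michael adduct, and C1 forms without facial control so 17 is separated from its C1 epimer.

**Step 10**
Reactants: 17 dearomatised phloroglucinol methyl ether with the sulfonylallyl arm on C1; 9 prenyl bromide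
Product: 20 bicyclic 7-prenyl-7-(phenylsulfonyl) vinylogous ester (7-prenyl exo), via Michael adduct 18 (not isolated), via lithium carbanion 19 (not isolated)
Conditions: KOt-Bu (10 mol %), THF, 0 °C → rt; then lithium diisopropylamide (LDA), −78 °C, 5 min; prenyl bromide, DMPU, −78 → −40 °C
Reagents that add atoms: none
Why: Catalytic tert-butoxide converts the vinylogous acid 17 into its C5 enolate, which adds to the CH2 terminus of the tethered vinyl sulfone (6-endo-trig, ring A), the closest known reaction type being the base-mediated annulation of dearomatised phloroglucinols with acrylate-type acceptors; the C7 carbanion is far too basic to persist beside the stabilised enolate and is protonated by a second molecule of 17, so the closure runs as a proton-transfer chain to neutral 18. The bridgehead C5 can form only on the ring face that carries the C1 arm, so its configuration follows from C1. LDA then removes the sulfone α-hydrogen at C7, by some nine pK units the most acidic C–H left, and the tertiary sulfonyl carbanion 19 is alkylated by prenyl bromide from the open exo face, an ordinary α-sulfonyl carbanion alkylation. This places prenyl exo and the sulfonyl group endo, which does not matter because C7 is reset in step 11. Two selectivities are needed: C- rather than O-attack of the ambident enolate, favoured by the soft acceptor and the tight ion pair in THF, and alkylation of 19 faster than its retro-Michael collapse to the stabilised enolate, for which the carbanion is made at −78 °C and quenched within minutes. C3 cannot act as a nucleophile in the first stage because O2 is methylated.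

**Step 11**
Reactants: 20 bicyclic 7-prenyl-7-(phenylsulfonyl) vinylogous ester
Product: 21 2-methoxy-8,8-dimethyl-1,7-diprenyl-5-[(S)-lavandulyl]bicyclo[3.3.1]non-2-ene-4,9-dione (7-prenyl endo)
Conditions: sodium amalgam (Na/Hg, 6% Na), Na2HPO4, MeOH/THF, −20 °C
Reagents that add atoms: none
Why: Reductive desulfonylation (electron transfer, loss of sulfinate, reduction to the C7 carbanion) with protonation by methanol from the open exo face, which leaves prenyl endo as in the target; the hindered C9 ketone and the vinylogous ester should be reduced more slowly than the sulfone at this temperature.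

**Step 12**
Reactants: 22 vanillic acid
Product: 23 tert-butyldimethylsilyl 4-[(tert-butyldimethylsilyl)oxy]-3-methoxybenzoate
Conditions: TBSCl (2.2 equiv), imidazole, DMF, rt
Reagents that add atoms: tert-butyldimethylsilyl chloride, CC(C)(C)[Si](C)(C)Cl
Why: Routine silylation of both the phenol and the carboxylic acid.

**Step 13**
Reactants: 23 tert-butyldimethylsilyl 4-[(tert-butyldimethylsilyl)oxy]-3-methoxybenzoate
Product: 24 4-[(tert-butyldimethylsilyl)oxy]-3-methoxybenzoyl chloride
Conditions: (COCl)2, DMF (cat.), CH2Cl2, 0 °C → rt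
Reagents that add atoms: oxalyl chloride, O=C(Cl)C(Cl)=O
Why: Direct conversion of a silyl ester into the acid chloride by Vilsmeier-type activation under neutral conditions, which keeps the aryl silyl ether.

**Step 14**
Reactants: 21 bicyclic vinylogous ester (7-prenyl endo); 24 4-[(tert-butyldimethylsilyl)oxy]-3-methoxybenzoyl chloride
Product: 26 3-aroyl bicyclic vinylogous ester, via vinyllithium 25 (not isolated)
Conditions: lithium 2,2,6,6-tetramethylpiperidide (LiTMP), THF, −78 °C; then 24, −78 → −40 °C
Reagents that add atoms: none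
Why: Vinylic α-lithiation of the vinylogous ester at C3 with a hindered amide base and C-acylation with the aroyl chloride, a known way of placing the acyl group on such bicyclic cores; both bridgeheads are quaternary, so no other site can be metalated.

**Step 15**
Reactants: 26 3-aroyl bicyclic vinylogous ester
Product: 27 target
Conditions: LiOH, dioxane/H2O, 90 °C; then 1 M HCl
Reagents that add atoms: lithium hydroxide, [Li+].[OH-]
Why: Hydroxide cleaves the vinylogous methyl ester by addition–elimination and the aryl silyl ether at silicon in one operation, with no stereocentre affected.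

**Compound list**
1 | (R)-lavandulol, (2R)-5-methyl-2-(prop-1-en-2-yl)hex-4-en-1-ol | C=C(C)[C@@H](CC=C(C)C)CO | starting material
2 | (R)-lavandulyl iodide, (2R)-1-iodo-5-methyl-2-(prop-1-en-2-yl)hex-4-ene | C=C(C)[C@@H](CC=C(C)C)CI | intermediate
3 | 3-methylbuta-1,2-diene | CC(C)=C=C | starting material
4 | 1-iodo-3-methyl-2-(phenylsulfonyl)but-2-ene | CC(C)=C(CI)S(=O)(=O)c1ccccc1 | intermediate
5 | 5-methoxyresorcinol (5-methoxybenzene-1,3-diol) | COc1cc(O)cc(O)c1 | starting material
6 | 1-methoxy-3,5-bis(methoxymethoxy)benzene | COCOc1cc(OC)cc(OCOC)c1 | intermediate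
7 | [4-methoxy-2,6-bis(methoxymethoxy)phenyl]lithium | [Li]c1c(OCOC)cc(OC)cc1OCOC | intermediate (not isolated)
8 | 2-[(S)-lavandulyl]-5-methoxy-1,3-bis(methoxymethoxy)benzene | C=C(C)[C@@H](CC=C(C)C)Cc1c(OCOC)cc(OC)cc1OCOC | intermediate
9 | prenyl bromide (1-bromo-3-methylbut-2-ene) | CC(C)=CCBr | starting material
10 | aryllithium of 8, lithium on the ring carbon between OMe and OMOM | C=C(C)[C@@H](CC=C(C)C)Cc1c(OCOC)cc(OC)c([Li])c1OCOC | intermediate (not isolated)
11 | 1-methoxy-3,5-bis(methoxymethoxy)-2-prenyl-4-[(S)-lavandulyl]benzene | C=C(C)[C@@H](CC=C(C)C)Cc1c(OCOC)cc(OC)c(CC=C(C)C)c1OCOC | intermediate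
12 | 5-methoxy-4-prenyl-2-[(S)-lavandulyl]benzene-1,3-diol | C=C(C)[C@@H](CC=C(C)C)Cc1c(O)cc(OC)c(CC=C(C)C)c1O | intermediate
13 | 3-methoxy-2-prenyl-6-[(S)-lavandulyl]-5-[(triisopropylsilyl)oxy]phenol | C=C(C)[C@@H](CC=C(C)C)Cc1c(O[Si](C(C)C)(C(C)C)C(C)C)cc(OC)c(CC=C(C)C)c1O | intermediate
14 | 3-methyl-2-(phenylsulfonyl)but-2-en-1-yl ether of phenol 13 | C=C(C)[C@@H](CC=C(C)C)Cc1c(O[Si](C(C)C)(C(C)C)C(C)C)cc(OC)c(CC=C(C)C)c1OCC(=C(C)C)S(=O)(=O)c1ccccc1 | intermediate
15 | cesium phenoxide formed from 14 by loss of the silyl group | C=C(C)[C@@H](CC=C(C)C)Cc1c([O-])cc(OC)c(CC=C(C)C)c1OCC(=C(C)C)S(=O)(=O)c1ccccc1.[Cs+] | intermediate (not isolated)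
16 | cesium enolate of 17 | C=C(C)[C@@H](CC=C(C)C)CC1=C([O-])[C@@](CC=C(C)C)(C(C)(C)C(=C)S(=O)(=O)c2ccccc2)C(OC)=CC1=O.[Cs+] | intermediate (not isolated)
17 | (4R)-3-hydroxy-5-methoxy-4-[2-methyl-3-(phenylsulfonyl)but-3-en-2-yl]-4-prenyl-2-[(S)-lavandulyl]cyclohexa-2,5-dien-1-one (quaternary ring carbon = C1 of the target) | C=C(C)[C@@H](CC=C(C)C)CC1=C(O)[C@@](CC=C(C)C)(C(C)(C)C(=C)S(=O)(=O)c2ccccc2)C(OC)=CC1=O | intermediate
18 | 2-methoxy-8,8-dimethyl-7-(phenylsulfonyl)-1-prenyl-5-[(S)-lavandulyl]bicyclo[3.3.1]non-2-ene-4,9-dione, bridgeheads as in the target, C7 epimers | C=C(C)[C@@H](CC=C(C)C)C[C@@]12CC(S(=O)(=O)c3ccccc3)C(C)(C)[C@@](CC=C(C)C)(C(OC)=CC1=O)C2=O | intermediate (not isolated)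
19 | 7-lithio derivative of 18 (configurationally labile at C7) | C=C(C)[C@@H](CC=C(C)C)C[C@@]12CC([Li])(S(=O)(=O)c3ccccc3)C(C)(C)[C@@](CC=C(C)C)(C(OC)=CC1=O)C2=O | intermediate (not isolated)
20 | 2-methoxy-8,8-dimethyl-7-(phenylsulfonyl)-1,7-diprenyl-5-[(S)-lavandulyl]bicyclo[3.3.1]non-2-ene-4,9-dione, bridgeheads as in the target, 7-prenyl exo and sulfonyl endo | C=C(C)[C@@H](CC=C(C)C)C[C@@]12C[C@@](CC=C(C)C)(S(=O)(=O)c3ccccc3)C(C)(C)[C@@](CC=C(C)C)(C(OC)=CC1=O)C2=O | intermediate
21 | 2-methoxy-8,8-dimethyl-1,7-diprenyl-5-[(S)-lavandulyl]bicyclo[3.3.1]non-2-ene-4,9-dione, bridgeheads as in the target, 7-prenyl endo | C=C(C)[C@@H](CC=C(C)C)C[C@@]12C[C@@H](CC=C(C)C)C(C)(C)[C@@](CC=C(C)C)(C(OC)=CC1=O)C2=O | intermediate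
22 | vanillic acid | COc1cc(C(=O)O)ccc1O | starting material
23 | tert-butyldimethylsilyl 4-[(tert-butyldimethylsilyl)oxy]-3-methoxybenzoate | COc1cc(C(=O)O[Si](C)(C)C(C)(C)C)ccc1O[Si](C)(C)C(C)(C)C | intermediate
24 | 4-[(tert-butyldimethylsilyl)oxy]-3-methoxybenzoyl chloride | COc1cc(C(Cl)=O)ccc1O[Si](C)(C)C(C)(C)C | intermediate
25 | 3-lithio derivative of 21 | C=C(C)[C@@H](CC=C(C)C)C[C@@]12C[C@@H](CC=C(C)C)C(C)(C)[C@@](CC=C(C)C)(C(OC)=C([Li])C1=O)C2=O | intermediate (not isolated)
26 | 3-{4-[(tert-butyldimethylsilyl)oxy]-3-methoxybenzoyl} derivative of 21 | C=C(C)[C@@H](CC=C(C)C)C[C@@]12C[C@@H](CC=C(C)C)C(C)(C)[C@@](CC=C(C)C)(C(OC)=C(C(=O)c3ccc(O[Si](C)(C)C(C)(C)C)c(OC)c3)C1=O)C2=O | intermediate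
27 | (1R,5R,7R)-4-hydroxy-3-(4-hydroxy-3-methoxybenzoyl)-8,8-dimethyl-1,7-diprenyl-5-[(S)-lavandulyl]bicyclo[3.3.1]non-3-ene-2,9-dione | C=C(C)[C@@H](CC=C(C)C)C[C@@]12C[C@@H](CC=C(C)C)C(C)(C)[C@@](CC=C(C)C)(C(=O)C(C(=O)c3ccc(O)c(OC)c3)=C1O)C2=O | target

**Step count**
Total: 15 steps. Longest linear sequence: 11 steps (5 → 27 through steps 3–11, 14 and 15).

**Steps most likely to fail**

Step 10 (key step). Three processes threaten it: closure of the enolate through oxygen instead of C5; ring opening of the C7 carbanion by retro-Michael expulsion of the stabilised C5 enolate (or metalation at C3) before it is alkylated; and slow alkylation at the congested C7. Fallback: from 17 only the ring closure is run (catalytic KOt-Bu) and Michael adduct 18 is isolated. NaBH4 in MeOH at 0 °C should reduce only the bridging C9 ketone, giving the C9 carbinol F1, which is silylated (TESOTf, 2,6-lutidine) to the triethylsilyl ether F2. With C9 no longer a carbonyl group, C5 is a poor leaving group, so the sulfonyl carbanion (LDA, THF, −78 °C) can be prenylated without ring opening to give the 7-prenyl silyl ether F3. TBAF then frees the 7-prenyl carbinol F4, and Dess–Martin oxidation rejoins the route at 20.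

Step 9. The sulfonylallyl unit may shift to the lavandulyl-bearing ortho carbon, or move on by a second [3,3] shift to C3 with rearomatisation, and facial control at C1 is absent. Fallback: ether 14 is brominated at its only free ring position (NBS, MeCN, −40 °C) to give the C3-bromo ether F5, so that an onward shift to C3 can no longer end in an arene. Desilylation and rearrangement as in step 9 give the 3-bromo dienone F6, and zinc in acetic acid removes the vinylic bromine to rejoin the route at 17. This does not cure the competition between C1 and C5, which is still resolved by chromatography.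

Step 11. The amalgam may also reduce the C9 ketone or the vinylogous ester, and protonation of C7 from the endo face would give the exo-prenyl epimer. Fallback: the order of events is changed so that the carbonyl groups are masked as anions during the reduction. Compound 20 is lithiated at C3 and aroylated with 24 as in step 14 to give the 3-aroyl sulfone F7, and LiOH as in step 15 gives the 7-phenylsulfonyl trione F8. Its sodium enolate-phenoxide (NaOMe, MeOH) is then treated with sodium amalgam at −20 °C, giving 27 directly.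

**Further compounds**
F1 | step 10 | C9 carbinol of 18 (C7 and C9 epimers) | C=C(C)[C@@H](CC=C(C)C)C[C@@]12CC(S(=O)(=O)c3ccccc3)C(C)(C)[C@@](CC=C(C)C)(C(OC)=CC1=O)C2O
F2 | step 10 | triethylsilyl ether of F1 | C=C(C)[C@@H](CC=C(C)C)C[C@@]12CC(S(=O)(=O)c3ccccc3)C(C)(C)[C@@](CC=C(C)C)(C(OC)=CC1=O)C2O[Si](CC)(CC)CC
F3 | step 10 | 7-prenyl-7-(phenylsulfonyl) C9 triethylsilyl ether (7-prenyl exo) | C=C(C)[C@@H](CC=C(C)C)C[C@@]12C[C@@](CC=C(C)C)(S(=O)(=O)c3ccccc3)C(C)(C)[C@@](CC=C(C)C)(C(OC)=CC1=O)C2O[Si](CC)(CC)CC
F4 | step 10 | 7-prenyl-7-(phenylsulfonyl) C9 carbinol | C=C(C)[C@@H](CC=C(C)C)C[C@@]12C[C@@](CC=C(C)C)(S(=O)(=O)c3ccccc3)C(C)(C)[C@@](CC=C(C)C)(C(OC)=CC1=O)C2O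
F5 | step 9 | C3-bromo derivative of ether 14 | C=C(C)[C@@H](CC=C(C)C)Cc1c(O[Si](C(C)C)(C(C)C)C(C)C)c(Br)c(OC)c(CC=C(C)C)c1OCC(=C(C)C)S(=O)(=O)c1ccccc1
F6 | step 9 | 3-bromo derivative of dienone 17 (bromine on the CH carbon between C–OMe and C=O) | C=C(C)[C@@H](CC=C(C)C)CC1=C(O)[C@@](CC=C(C)C)(C(C)(C)C(=C)S(=O)(=O)c2ccccc2)C(OC)=C(Br)C1=O
F7 | step 11 | 3-{4-[(tert-butyldimethylsilyl)oxy]-3-methoxybenzoyl} derivative of 20 | C=C(C)[C@@H](CC=C(C)C)C[C@@]12C[C@@](CC=C(C)C)(S(=O)(=O)c3ccccc3)C(C)(C)[C@@](CC=C(C)C)(C(OC)=C(C(=O)c3ccc(O[Si](C)(C)C(C)(C)C)c(OC)c3)C1=O)C2=O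
F8 | step 11 | 7-(phenylsulfonyl) derivative of 27 (7-prenyl exo) | C=C(C)[C@@H](CC=C(C)C)C[C@@]12C[C@@](CC=C(C)C)(S(=O)(=O)c3ccccc3)C(C)(C)[C@@](CC=C(C)C)(C(=O)C(C(=O)c3ccc(O)c(OC)c3)=C1O)C2=O
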